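The route rests on breaking C8–C9 of ring B. The C8 tertiary carbinol and the C9 CH2 branch (C11) trans to it are the 1,2-pattern left by reductive coupling of a ketone with the β-carbon of an enoate. One-electron reduction of a C8 methyl ketone tethered to a C9=C11 enoate therefore forges C8–C9, re-closes ring B and sets C8 and C9 together, leaving C12 as an ester for the later C12–C13 coupling. The precursor 17 is the ring-B-seco keto enoate on a cis-substituted ring A (C3 as dioxolane, tert-butyl ester to block lactonisation). It comes from ozonolysis of a Δ8 cis-decalin made from (S)-Wieland–Miescher ketone.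

Key step: step 11

Numbering remark: positions follow the target (ring A = C1–C5 and C10, ring B = C5–C10, C11 and C12 = the first two side-chain carbons on C9); β is the face of the C10 methyl, α the opposite face.

Step 1
Reactants: 1 (S)-Wieland–Miescher ketone
Product: 2 (4aS,5S)-5-hydroxy-4a-methyl-4,4a,5,6,7,8-hexahydronaphthalen-2(3H)-one (9β-hydroxy-Δ4-3-ketone)
Conditions: NaBH4 (0.3 equiv), EtOH, −10 °C
Reagents that add atoms: none
Why: Chemoselective NaBH4 reduction: the saturated C9 ketone is far more electrophilic than the vinylogous C3 enone carbonyl, and hydride adds from the face opposite the C10 methyl, which sets the new C9 carbinol with its hydroxyl β (cis to that methyl).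

Step 2
Reactants: 2 9β-hydroxy-Δ4-3-ketone
Product: 4 9β-hydroxy-4,4,10β-trimethyl-Δ5-octalin-3-one, via 4-methyl enone 3 (not isolated)
Conditions: t-BuOK (3 equiv), MeI (5 equiv), t-BuOH, 25 °C
Reagents that add atoms: iodomethane, CI
Why: Deconjugative α,α-dialkylation of an enone: the extended potassium dienolate is methylated at C4, enone 3 re-enolises and the second C4 methylation leaves the alkene at C5=C6; no stereocentre is formed and C-alkylation of the dienolate is expected to outpace O-methylation of the hindered secondary alcohol in t-BuOH.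

Step 3
Reactants: 4 9β-hydroxy-4,4,10β-trimethyl-Δ5-octalin-3-one
Product: 5 9β-hydroxy-4,4,10β-trimethyl-5β-decalin-3-one (cis-fused; 9-OH, 10-CH3 and 5-H all β)
Conditions: [Ir(cod)(PCy3)(py)]PF6 (5 mol %), H2 (1 atm), CH2Cl2, 25 °C
Reagents that add atoms: none
Why: Hydroxyl-directed homogeneous hydrogenation: the cationic iridium centre binds the homoallylic 9β-OH and hands both hydrogens to the β face of C5=C6, so H5 enters cis to the C10 methyl and the ring fusion becomes cis, the opposite of what an undirected catalyst approaching anti to that methyl would give.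

Step 4
Reactants: 5 cis-fused hydroxy ketone
Product: 6 3,3-ethylenedioxy-4,4,10β-trimethyl-5β-decalin-9β-ol
Conditions: ethylene glycol, p-TsOH·H2O (cat.), benzene, reflux, Dean–Stark
Reagents that add atoms: ethylene glycol, OCCO
Why: Acid-catalysed ketalisation pulled to completion by azeotropic removal of water; C3 is the only carbonyl and, with C4 quaternary, the C5 centre cannot epimerise.

Step 5
Reactants: 6 hydroxy dioxolane
Product: 7 3,3-ethylenedioxy-4,4,10β-trimethyl-5β-decalin-9-one
Conditions: (n-Pr4N)RuO4 (5 mol %), NMO, 4 Å MS, CH2Cl2, 25 °C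
Reagents that add atoms: none
Why: Ley–Griffith oxidation of the secondary alcohol under neutral conditions that spare the dioxolane; no stereocentre changes.

Step 6
Reactants: 7 C9 ketone
Product: 9 3,3-ethylenedioxy-4,4,8,10β-tetramethyl-5β-decalin-9-one (C8 epimers), via lithium enolate 8 (not isolated)
Conditions: LiN(i-Pr)2 (1.1 equiv), THF, −78 °C; MeI, −78 → 0 °C
Reagents that add atoms: iodomethane, CI
Why: Enolate alkylation: with C10 quaternary the ketone can enolise only toward C8 and is mono-methylated there; the new C8 centre (either epimer) is of no consequence because it becomes sp2 in step 7.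

Step 7
Reactants: 9 8-methyl C9 ketone
Product: 11 3,3-ethylenedioxy-4,4,8,10β-tetramethyl-5β-Δ8-octalin-9-yl trifluoromethanesulfonate, via lithium enolate 10 (not isolated)
Conditions: LiN(i-Pr)2 (1.2 equiv), THF, −78 → 0 °C; PhNTf2, 0 → 25 °C
Reagents that add atoms: N-phenylbis(trifluoromethanesulfonimide), O=S(=O)(N(c1ccccc1)S(=O)(=O)C(F)(F)F)C(F)(F)F
Why: Enol triflate formation: the only available enolate (C8=C9) is O-sulfonylated, as is routine for 2,2,6-trialkylcyclohexanones, which fixes the alkene position without any cationic intermediate that could provoke a methyl shift from C10.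

Step 8
Reactants: 11 enol triflate
Product: 12 3,3-ethylenedioxy-4,4,8,10β-tetramethyl-5β-Δ8-octalin (C8=C9 alkene)
Conditions: Pd(OAc)2 (5 mol %), PPh3 (10 mol %), HCO2H (2 equiv), n-Bu3N (3 equiv), DMF, 60 °C
Reagents that add atoms: none
Why: Palladium-catalysed formate reduction of a vinyl triflate (oxidative addition, formate exchange, decarboxylation, C–H reductive elimination) replaces OTf by H and keeps the double bond at C8=C9.

Step 9
Reactants: 12 Δ8 alkene
Product: 14 4,4-ethylenedioxy-1,3,3-trimethyl-2-(3-oxobutyl)cyclohexane-1-carbaldehyde (8,9-seco keto aldehyde; CHO and oxobutyl arm cis), via ozonide 13 (not isolated)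
Conditions: O3, CH2Cl2, −78 °C; PPh3, −78 → 25 °C
Reagents that add atoms: ozone, [O-][O+]=O
Why: Ozonolysis with reductive work-up cleaves the only alkene and unveils the C8 methyl ketone together with the C9 aldehyde; the aldehyde sits on quaternary C10 and cannot enolise, and C5 and C10 are untouched.

Step 10
Reactants: 14 keto aldehyde; 15 tert-butyl diethylphosphonoacetate
Product: 17 tert-butyl (E)-3-[4,4-ethylenedioxy-1,3,3-trimethyl-2-(3-oxobutyl)cyclohexyl]acrylate (acrylate and oxobutyl arms cis), via sodium phosphonate 16 (not isolated)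
Conditions: NaH (1.1 equiv), 15 (1.2 equiv), THF, 0 °C; then 14, 0 → 25 °C
Reagents that add atoms: none
Why: Horner–Wadsworth–Emmons olefination: the stabilised phosphonate anion adds to the aldehyde much faster than to the methyl ketone and, held in slight excess over NaH, is too weak a base to trigger an aldol between the two carbonyls; the E alkene follows from the usual equilibration of the adducts, and the tert-butyl ester is chosen so that the later C8 alkoxide cannot lactonise.

Step 11
Reactants: 17 keto enoate
Product: 18 tert-butyl 2-(3,3-ethylenedioxy-8α-hydroxy-4,4,8β,10β-tetramethyl-5β-decalin-9β-yl)acetate (9α-H)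
Conditions: SmI2 (2.5 equiv, 0.1 M in THF), HMPA (10 equiv), t-BuOH (2 equiv), THF, −78 → 0 °C
Reagents that add atoms: none
Why: SmI2–HMPA transfers one electron to the C8 ketone, the samarium ketyl attacks C9 (the enoate β-carbon) with its carbon, a second electron turns the α-ester radical into a samarium enolate and t-BuOH protonates C11; this is the SmI2 ketyl–olefin (ketone–enoate) reductive cyclisation, the chemical counterpart of cathodic ketone–enoate cyclisation. Ring B closes 6-exo-trig through a chair in which the two cis-disposed arms on ring A (C9 on C10, C6 on C5) become the new ring. C9 is controlled by ring A: with C11 on the face of the C10 methyl the chair is free of severe contacts, whereas the other face would place C11 axial against the C4–C5 bond or force the flipped chair with the C8 methyl axial against C1, so C11 should end up cis to the C10 methyl. C8 is controlled by the ketyl: the electron-rich O–Sm(HMPA)n group stays away from the enoate, and both the diequatorial and the diaxial O8/C11 arrangement give OH trans to the C9 branch. The step needs exactly this facial and trans selectivity and is helped by the quaternary C10 (no enolisable or eliminable position next to the acceptor), the dioxolane that hides C3 and disfavours the ring A chair with an axial C5 chain, and the tert-butyl ester that keeps the samarium alkoxide from lactonising; the residual cost is the 1,3 contact of the C8 and C10 methyls in the diequatorial mode.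

Step 12
Reactants: 18 hydroxy ester
Product: 19 tert-butyl 2-(3,3-ethylenedioxy-4,4,8β,10β-tetramethyl-8α-triethylsilyloxy-5β-decalin-9β-yl)acetate
Conditions: Et3SiOTf (1.3 equiv), 2,6-lutidine, CH2Cl2, −78 → 0 °C
Reagents that add atoms: triethylsilyl trifluoromethanesulfonate, CC[Si](CC)(CC)OS(=O)(=O)C(F)(F)F
Why: Silyl triflate silylation of a hindered tertiary alcohol; masking O8 now ensures that no free hydroxyl ever faces a leaving group or a carbon–metal bond at C12 (no tetrahydrofuran closure, no internal protonation), and a silyl ester formed by accident from the tert-butyl ester would be reduced to the same alcohol in step 13.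

Step 13
Reactants: 19 silyl ether ester
Product: 20 2-(3,3-ethylenedioxy-4,4,8β,10β-tetramethyl-8α-triethylsilyloxy-5β-decalin-9β-yl)ethanol
Conditions: LiAlH4, THF, 0 → 25 °C
Reagents that add atoms: none
Why: Hydride reduction of the ester to the C12 primary alcohol; the silyl ether and the dioxolane are inert to LiAlH4.

Step 14
Reactants: 20 primary alcohol
Product: 21 9β-(2-iodoethyl)-3,3-ethylenedioxy-4,4,8β,10β-tetramethyl-8α-triethylsilyloxy-5β-decalin
Conditions: I2, PPh3, imidazole, CH2Cl2, 0 → 25 °C
Reagents that add atoms: iodine, II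
Why: Appel-type iodination: the alkoxyphosphonium ion of the unhindered primary alcohol is displaced by iodide in an SN2 step, with imidazole buffering the acid so that the ketal and silyl ether survive.

Step 15
Reactants: 22 propargyl bromide; 23 geranyl bromide
Product: 25 (E)-6,10-dimethylundeca-5,9-dien-1-yne, via 1,3-dilithiopropyne 24 (not isolated)
Conditions: n-BuLi (2 equiv), TMEDA, Et2O–hexane, −78 °C; then 23, −78 → 25 °C; H2O
Reagents that add atoms: none
Why: Propargylation of an allylic halide: bromine–lithium exchange and deprotonation give 1,3-dilithiopropyne, which is alkylated at its sp3 carbon by direct SN2 attack on the primary allylic bromide, so the E alkene of 23 is kept and the terminal alkyne appears on aqueous quench.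

Step 16
Reactants: 25 enyne
Product: 27 (1E,5E)-1-iodo-2,6,10-trimethylundeca-1,5,9-triene, via alkenylalane 26 (not isolated)
Conditions: Me3Al (2 equiv), Cp2ZrCl2 (0.25 equiv), CH2Cl2, 0 → 25 °C; then I2, THF, −30 → 0 °C
Reagents that add atoms: trimethylaluminium, C[Al](C)C; iodine, II
Why: Negishi zirconium-catalysed carboalumination adds methyl and aluminium syn across the terminal alkyne with aluminium on the terminal carbon, and iodinolysis proceeds with retention, which fixes the E geometry of the future C13=C14 bond.

Step 17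
Reactants: 21 primary iodide; 27 vinyl iodide
Product: 29 3,3-ethylenedioxy 8-O-triethylsilyl derivative of the target, via alkylzinc iodide 28 (not isolated)
Conditions: Zn dust (activated), LiCl, THF, 40 °C; then 27, Pd(PPh3)4 (5 mol %), THF, 25 → 50 °C
Reagents that add atoms: none
Why: Negishi sp3–sp2 cross-coupling: zinc inserts into the primary C–I bond and the alkylzinc iodide transmetalates to the alkenylpalladium iodide formed from 27, reductive elimination joining C12 to C13 with retention of the E geometry; ketal, silyl ether and the remote trisubstituted alkenes do not interfere.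

Step 18
Reactants: 29 protected coupling product
Product: 30 target IN0671
Conditions: HCl (1 M aq.), THF, 25 °C
Reagents that add atoms: water, O
Why: Dilute aqueous acid hydrolyses the triethylsilyl ether and the dioxolane in one operation at an acidity too low to ionise the C8 tertiary carbinol or to protonate the trisubstituted alkenes; no stereocentre is touched.

Compound list
1 | (S)-Wieland–Miescher ketone, (8aS)-8a-methyl-3,4,8,8a-tetrahydronaphthalene-1,6(2H,7H)-dione | C[C@]12CCC(=O)C=C1CCCC2=O | starting material
2 | (4aS,5S)-5-hydroxy-4a-methyl-4,4a,5,6,7,8-hexahydronaphthalen-2(3H)-one (9β-hydroxy-Δ4-3-ketone) | O[C@@H]1[C@@]2(C)CCC(=O)C=C2CCC1 | intermediate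
3 | 9β-hydroxy-4,10β-dimethyl-Δ4-octalin-3-one (not isolated) | O[C@@H]1[C@@]2(C)CCC(=O)C(C)=C2CCC1 | intermediate
4 | 9β-hydroxy-4,4,10β-trimethyl-Δ5-octalin-3-one | O[C@@H]1[C@@]2(C)CCC(=O)C(C)(C)C2=CCC1 | intermediate
5 | 9β-hydroxy-4,4,10β-trimethyl-5β-decalin-3-one (cis-fused) | O[C@@H]1[C@@]2(C)CCC(=O)C(C)(C)[C@H]2CCC1 | intermediate
6 | 3,3-ethylenedioxy-4,4,10β-trimethyl-5β-decalin-9β-ol | O[C@@H]1[C@@]2(C)CCC3(OCCO3)C(C)(C)[C@H]2CCC1 | intermediate
7 | 3,3-ethylenedioxy-4,4,10β-trimethyl-5β-decalin-9-one | O=C1[C@@]2(C)CCC3(OCCO3)C(C)(C)[C@H]2CCC1 | intermediate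
8 | lithium C8=C9 enolate of 7 (not isolated) | C1=C(O[Li])[C@@]2(C)CCC3(OCCO3)C(C)(C)[C@H]2CC1 | intermediate
9 | 3,3-ethylenedioxy-4,4,8,10β-tetramethyl-5β-decalin-9-one (C8 epimers, configuration not controlled) | O=C1[C@@]2(C)CCC3(OCCO3)C(C)(C)[C@H]2CCC1C | intermediate
10 | lithium C8=C9 enolate of 9 (not isolated) | CC1=C(O[Li])[C@@]2(C)CCC3(OCCO3)C(C)(C)[C@H]2CC1 | intermediate
11 | 3,3-ethylenedioxy-4,4,8,10β-tetramethyl-5β-Δ8-octalin-9-yl trifluoromethanesulfonate | CC1=C(OS(=O)(=O)C(F)(F)F)[C@@]2(C)CCC3(OCCO3)C(C)(C)[C@H]2CC1 | intermediate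
12 | 3,3-ethylenedioxy-4,4,8,10β-tetramethyl-5β-Δ8-octalin | CC1=C[C@@]2(C)CCC3(OCCO3)C(C)(C)[C@H]2CC1 | intermediate
13 | 8,9-ozonide (1,2,4-trioxolane) of 12 (not isolated) | CC12OOC(O1)[C@@]3(C)CCC4(OCCO4)C(C)(C)[C@H]3CC2 | intermediate
14 | 4,4-ethylenedioxy-1,3,3-trimethyl-2-(3-oxobutyl)cyclohexane-1-carbaldehyde (CHO and oxobutyl arm cis) | O=C[C@@]1(C)CCC2(OCCO2)C(C)(C)[C@H]1CCC(C)=O | intermediate
15 | tert-butyl diethylphosphonoacetate | CCOP(=O)(CC(=O)OC(C)(C)C)OCC | starting material
16 | sodium salt of 15 (not isolated) | CCOP(=O)([CH-]C(=O)OC(C)(C)C)OCC.[Na+] | intermediate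
17 | tert-butyl (E)-3-[4,4-ethylenedioxy-1,3,3-trimethyl-2-(3-oxobutyl)cyclohexyl]acrylate (arms cis) | CC(C)(C)OC(=O)/C=C/[C@@]1(C)CCC2(OCCO2)C(C)(C)[C@H]1CCC(C)=O | intermediate
18 | tert-butyl 2-(3,3-ethylenedioxy-8α-hydroxy-4,4,8β,10β-tetramethyl-5β-decalin-9β-yl)acetate | CC(C)(C)OC(=O)C[C@@H]1[C@@]2(C)CCC3(OCCO3)C(C)(C)[C@H]2CC[C@@]1(C)O | intermediate
19 | tert-butyl 2-(3,3-ethylenedioxy-4,4,8β,10β-tetramethyl-8α-triethylsilyloxy-5β-decalin-9β-yl)acetate | CC(C)(C)OC(=O)C[C@@H]1[C@@]2(C)CCC3(OCCO3)C(C)(C)[C@H]2CC[C@@]1(C)O[Si](CC)(CC)CC | intermediate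
20 | 2-(3,3-ethylenedioxy-4,4,8β,10β-tetramethyl-8α-triethylsilyloxy-5β-decalin-9β-yl)ethanol | OCC[C@@H]1[C@@]2(C)CCC3(OCCO3)C(C)(C)[C@H]2CC[C@@]1(C)O[Si](CC)(CC)CC | intermediate
21 | 9β-(2-iodoethyl)-3,3-ethylenedioxy-4,4,8β,10β-tetramethyl-8α-triethylsilyloxy-5β-decalin | ICC[C@@H]1[C@@]2(C)CCC3(OCCO3)C(C)(C)[C@H]2CC[C@@]1(C)O[Si](CC)(CC)CC | intermediate
22 | propargyl bromide (3-bromopropyne) | C#CCBr | starting material
23 | geranyl bromide | CC(C)=CCC/C(C)=C/CBr | starting material
24 | 1,3-dilithiopropyne (not isolated) | [Li]CC#C[Li] | intermediate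
25 | (E)-6,10-dimethylundeca-5,9-dien-1-yne | C#CCC/C=C(\C)CCC=C(C)C | intermediate
26 | dimethyl[(1E,5E)-2,6,10-trimethylundeca-1,5,9-trien-1-yl]alane (not isolated) | C[Al](C)/C=C(\C)CC/C=C(\C)CCC=C(C)C | intermediate
27 | (1E,5E)-1-iodo-2,6,10-trimethylundeca-1,5,9-triene | I/C=C(\C)CC/C=C(\C)CCC=C(C)C | intermediate
28 | alkylzinc iodide from 21 (C12–ZnI; not isolated) | I[Zn]CC[C@@H]1[C@@]2(C)CCC3(OCCO3)C(C)(C)[C@H]2CC[C@@]1(C)O[Si](CC)(CC)CC | intermediate
29 | 3,3-ethylenedioxy 8-O-triethylsilyl derivative of the target | CC(C)=CCC/C(C)=C/CC/C(C)=C/CC[C@@H]1[C@@]2(C)CCC3(OCCO3)C(C)(C)[C@H]2CC[C@@]1(C)O[Si](CC)(CC)CC | intermediate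
30 | IN0671, 8α-hydroxy-4,4,8β,10β-tetramethyl-9β-[(3E,7E)-4,8,12-trimethyltrideca-3,7,11-trienyl]-5β-decalin-3-one | CC(C)=CCC/C(C)=C/CC/C(C)=C/CC[C@@H]1[C@@]2(C)CCC(=O)C(C)(C)[C@H]2CC[C@@]1(C)O | target

Total step count: 18. Longest linear sequence: 16 steps from 1 (steps 1–14, 17 and 18); steps 15 and 16 make the side-chain fragment.

Steps most likely to fail

Step 11. The radical anion may close through the wrong face of C9 or with O8 cis to C11 (poor facial or trans selectivity), or ketone and enoate may be reduced without forming the C–C bond. The fallback closes the same C8–C9 bond by a two-electron carbonyl allylation and sets out from keto aldehyde 14. Aldehyde-selective Nozaki–Hiyama–Kishi vinylation (vinyl bromide, CrCl2, NiCl2 cat., DMF) would give allylic alcohol F1 (both carbinol epimers serve), and Ac2O/pyridine/DMAP the allylic acetate F2. Pd(PPh3)4 with InI would turn F2, through its π-allylpalladium species, into an allylindium reagent that adds through C9 to the C8 ketone in a closed six-membered transition state, closing ring B as vinyl carbinol F3; the C8/C9 configuration would have to be confirmed at this point. Et3SiOTf/2,6-lutidine would give silyl ether F4, and 9-BBN followed by NaOH/H2O2 would hydroborate the vinyl group at its terminus, which comes back to the route at alcohol 20.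

Step 3. Direction by the hydroxyl may be incomplete (hydrogen delivered to the α face, trans-decalin), or the catalyst may stall on the hindered trisubstituted alkene. The fallback fixes the ring fusion before C4 becomes quaternary and sets out from hydroxy enone 2. Hydrogenation over Pd/C in EtOH–pyridine, which in 10-methyl-Δ4-3-octalones favours the cis-fused product, would give cis-fused hydroxy decalone F5. Exhaustive methylation with t-BuOK/MeI, relying on the enolisation of cis-fused 3-ketones toward C4, would then install the gem-dimethyl group and rejoin the route at 5.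

Step 17. Zinc insertion may be slow, the alkylzinc iodide may be protonated or homocoupled, or β-hydride elimination may occur at palladium. The fallback is a reductive cross-electrophile coupling that needs no preformed organometallic reagent. Enyne 25 would be carboaluminated as in step 16 and the alane quenched with N-bromosuccinimide to give vinyl bromide F6. Iodide 21 and F6 would then be joined with NiI2, 4,4′-di-tert-butyl-2,2′-bipyridine and Mn powder in DMA, which comes back to the route at 29.

Further compounds
F1 | step 11 | 4-[5,5-ethylenedioxy-2-(1-hydroxyprop-2-en-1-yl)-2,6,6-trimethylcyclohexyl]butan-2-one (carbinol epimers) | C=CC(O)[C@@]1(C)CCC2(OCCO2)C(C)(C)[C@H]1CCC(C)=O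
F2 | step 11 | acetate of F1 | C=CC(OC(C)=O)[C@@]1(C)CCC2(OCCO2)C(C)(C)[C@H]1CCC(C)=O
F3 | step 11 | 3,3-ethylenedioxy-4,4,8β,10β-tetramethyl-9β-vinyl-5β-decalin-8α-ol | C=C[C@@H]1[C@@]2(C)CCC3(OCCO3)C(C)(C)[C@H]2CC[C@@]1(C)O
F4 | step 11 | 8-O-triethylsilyl ether of F3 | C=C[C@@H]1[C@@]2(C)CCC3(OCCO3)C(C)(C)[C@H]2CC[C@@]1(C)O[Si](CC)(CC)CC
F5 | step 3 | 9β-hydroxy-10β-methyl-5β-decalin-3-one (cis-fused) | O[C@@H]1[C@@]2(C)CCC(=O)C[C@H]2CCC1
F6 | step 17 | (1E,5E)-1-bromo-2,6,10-trimethylundeca-1,5,9-triene | Br/C=C(\C)CC/C=C(\C)CCC=C(C)C
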